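Ring C is disconnected at C8a–O1, C4a–C4 and O1–C2. The feature used is that C4a and C8a sit side by side in ring A, holding the C4 carbonyl and O1 respectively, with the C5 oxygen next to C4a and the C8 prenyl next to C8a; ring A can therefore react as a C4a–C8a aryne polarised by the C5 alkoxy group. In one operation this aryne inserts into the C–O bond of an arylpropiolic acid and the freed phenoxide closes the pyranone, which also attaches ring B. The precursor is a hexasubstituted ortho-silylaryl triflate (5-OMOM, 7-OMe, 6,8-diprenyl; silicon on C4a, triflate on C8a). C3 hydroxylation and MOM removal finish the flavonol.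

Key step: step 11

Assumption: the target is achiral and its prenyl double bonds are trisubstituted, so no stereocentre or olefin geometry has to be controlled; step 5 is a statistical mono-protection of a symmetric diol, with bis-ether and unreacted diol returned to the pool.

Step 1
Reactants: 1 methyl 2,4,6-trihydroxybenzoate; 2 prenyl bromide (1-bromo-3-methylbut-2-ene)
Product: 3 methyl 2,4,6-trihydroxy-3,5-bis(3-methylbut-2-enyl)benzoate
Conditions: 2 (2.2 equiv), 10% aq KOH, 0 °C to rt
Reagents that add atoms: none
Why: The phloroglucinolate is an ambident nucleophile that alkylates at carbon in water, where the phenoxide oxygens are strongly solvated, and since the ester blocks C1 the two allylic SN2 alkylations can only fall on C3 and C5 (phenoxide C-prenylation of the acylphloroglucinol type).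

Step 2
Reactants: 3 methyl 2,4,6-trihydroxy-3,5-bis(3-methylbut-2-enyl)benzoate
Product: 4 methyl 2,6-dihydroxy-4-methoxy-3,5-bis(3-methylbut-2-enyl)benzoate
Conditions: Me2SO4 (1.0 equiv), K2CO3 (1.1 equiv), acetone, rt
Reagents that add atoms: dimethyl sulfate, COS(=O)(=O)OC
Why: The hydroxyl para to the ester is the most acidic and the only one not hydrogen-bonded to the ester, so one equivalent of a hard methylating agent under carbonate should cap it selectively (Williamson O-methylation).

Step 3
Reactants: 4 methyl 2,6-dihydroxy-4-methoxy-3,5-bis(3-methylbut-2-enyl)benzoate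
Product: 6 5-methoxy-4,6-bis(3-methylbut-2-enyl)benzene-1,3-diol, via benzoic acid 5 (not isolated)
Conditions: KOH, H2O/DMSO, 90 °C, N2; then AcOH to pH 5, 70 °C
Reagents that add atoms: none
Why: Saponification gives a 2,6-dihydroxybenzoic acid whose ipso carbon is activated by two ortho hydroxyls and a para methoxyl, so protodecarboxylation should proceed on gentle warming in acetic acid, which is too weak to cyclise the prenyl groups.

Step 4
Reactants: 6 5-methoxy-4,6-bis(3-methylbut-2-enyl)benzene-1,3-diol
Product: 7 2-bromo-5-methoxy-4,6-bis(3-methylbut-2-enyl)benzene-1,3-diol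
Conditions: NBS (1.0 equiv), CH2Cl2, −78 °C
Reagents that add atoms: N-bromosuccinimide, O=C1CCC(=O)N1Br
Why: C2 is the only free ring position and is activated by two ortho hydroxyls and a para methoxyl, so electrophilic aromatic bromination with one equivalent of NBS at low temperature should be far faster than attack on the trisubstituted olefins.

Step 5
Reactants: 7 2-bromo-5-methoxy-4,6-bis(3-methylbut-2-enyl)benzene-1,3-diol
Product: 8 2-bromo-5-methoxy-3-(methoxymethoxy)-4,6-bis(3-methylbut-2-enyl)phenol
Conditions: MOMCl (1.0 equiv), iPr2NEt, CH2Cl2, 0 °C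
Reagents that add atoms: chloromethyl methyl ether, COCCl
Why: O-alkylation of one of two equivalent phenols with a limiting amount of MOMCl (acetal ether formation) should give the mono-ether as the main product of a statistical desymmetrisation, from which bis-ether and diol are separable.

Step 6
Reactants: 8 2-bromo-5-methoxy-3-(methoxymethoxy)-4,6-bis(3-methylbut-2-enyl)phenol
Product: 9 [2-bromo-5-methoxy-3-(methoxymethoxy)-4,6-bis(3-methylbut-2-enyl)phenoxy]trimethylsilane
Conditions: HMDS, THF, 70 °C; evaporate
Reagents that add atoms: hexamethyldisilazane, C[Si](C)(C)N[Si](C)(C)C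
Why: O-silylation of the remaining phenol with HMDS needs no added base and leaves only volatile by-products, so the moisture-sensitive aryl silyl ether can be used directly after evaporation.

Step 7
Reactants: 9 [2-bromo-5-methoxy-3-(methoxymethoxy)-4,6-bis(3-methylbut-2-enyl)phenoxy]trimethylsilane
Product: 12 5-methoxy-3-(methoxymethoxy)-4,6-bis(3-methylbut-2-enyl)-2-(trimethylsilyl)phenyl trifluoromethanesulfonate, via aryllithium 10 (not isolated), via lithium silylphenoxide 11 (not isolated)
Conditions: n-BuLi, THF, −100 °C; then Tf2O, −100 to −78 °C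
Reagents that add atoms: trifluoromethanesulfonic anhydride, O=S(=O)(OS(=O)(=O)C(F)(F)F)C(F)(F)F
Why: Bromine–lithium exchange is faster than any deprotonation at this temperature, the aryllithium next to the silyl ether undergoes a 1,3 O-to-C silyl shift (retro-Brook rearrangement), and the phenoxide so formed is trapped by Tf2O, which is the standard entry to ortho-silylaryl triflates.

Step 8
Reactants: 13 isovanillin (3-hydroxy-4-methoxybenzaldehyde)
Product: 14 4-methoxy-3-(methoxymethoxy)benzaldehyde
Conditions: MOMCl, iPr2NEt, CH2Cl2, 0 °C to rt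
Reagents that add atoms: chloromethyl methyl ether, COCCl
Why: O-alkylation of the phenol under amine base (acetal ether formation) masks the only acidic, aryne-reactive hydroxyl of ring B with a group that tolerates organolithiums and fluoride.

Step 9
Reactants: 14 4-methoxy-3-(methoxymethoxy)benzaldehyde
Product: 15 4-(2,2-dibromoethenyl)-1-methoxy-2-(methoxymethoxy)benzene
Conditions: CBr4, PPh3, CH2Cl2, 0 °C
Reagents that add atoms: carbon tetrabromide, BrC(Br)(Br)Br
Why: First stage of the Corey–Fuchs reaction, in which the ylide Ph3P=CBr2 formed in the flask olefinates the aldehyde (Wittig type) under neutral conditions that leave the MOM ether intact.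

Step 10
Reactants: 15 4-(2,2-dibromoethenyl)-1-methoxy-2-(methoxymethoxy)benzene
Product: 17 3-[4-methoxy-3-(methoxymethoxy)phenyl]prop-2-ynoic acid, via lithium acetylide 16 (not isolated)
Conditions: n-BuLi (2.2 equiv), THF, −78 to 0 °C; CO2, −78 °C to rt; then 1 M HCl to pH 3, 0 °C
Reagents that add atoms: carbon dioxide, O=C=O
Why: Second stage of the Corey–Fuchs reaction, in which bromine–lithium exchange, 1,2-shift with loss of bromide and deprotonation give the lithium acetylide, which is carboxylated by CO2, and a cold, mildly acidic quench preserves the MOM ether.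

Step 11
Reactants: 12 5-methoxy-3-(methoxymethoxy)-4,6-bis(3-methylbut-2-enyl)-2-(trimethylsilyl)phenyl trifluoromethanesulfonate; 17 3-[4-methoxy-3-(methoxymethoxy)phenyl]prop-2-ynoic acid
Product: 20 7-methoxy-5-(methoxymethoxy)-2-[4-methoxy-3-(methoxymethoxy)phenyl]-6,8-bis(3-methylbut-2-enyl)chromen-4-one, via aryne 18 (not isolated), via caesium ynone phenoxide 19 (not isolated)
Conditions: 17 (1.2 equiv), CsF (4 equiv), THF, 125 °C, sealed tube
Reagents that add atoms: none
Why: Desilylation by fluoride and departure of triflate unmask aryne 18; O-arylation of the caesium salt of 17 at C8a leaves a carbanion on C4a that attacks the adjacent ester carbonyl (transient 4-exo-trig closure), and collapse of the four-membered alkoxide hands the acyl group to carbon to give ortho-acyl phenoxide 19, a net aryne insertion into the acid C–O bond. Conjugate addition of this phenoxide oxygen to the alkynone β-carbon (6-endo-dig oxa-Michael closure) and protonation at C3 then form the pyranone, the one ring that is closed. The closest known reaction type is the CsF-mediated union of simple ortho-silylaryl triflates with carboxylic acids to ortho-hydroxyaryl ketones, which runs on to flavones with arylpropiolic acids; here it is applied to a more heavily substituted aryne. The selectivity required is the regiochemistry of the first addition: the σ-accepting oxygen on C5 bends the strained triple bond unsymmetrically, so that the nucleophile attacks the flattened C8a and the carbanion emerges on C4a, where the neighbouring C–O bond stabilises it, and this electronic bias should outweigh the small steric penalty from the prenyl CH2 on C8. Heating favours acyl transfer over protonation of the aryl anion, the low solubility of CsF in THF keeps the aryne concentration small, and the slight excess of carboxylate helps capture to outrun ene reactions with prenyl double bonds. No stereocentre is formed.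

Step 12
Reactants: 20 7-methoxy-5-(methoxymethoxy)-2-[4-methoxy-3-(methoxymethoxy)phenyl]-6,8-bis(3-methylbut-2-enyl)chromen-4-one
Product: 23 3-hydroxy-7-methoxy-5-(methoxymethoxy)-2-[4-methoxy-3-(methoxymethoxy)phenyl]-6,8-bis(3-methylbut-2-enyl)chromen-4-one, via 3-lithioflavone 21 (not isolated), via dimethyl boronate 22 (not isolated)
Conditions: LiN(iPr)2, THF, −78 °C; B(OMe)3, −78 °C to rt; then AcOH, 30% H2O2, 0 °C to rt
Reagents that add atoms: hydrogen peroxide, OO
Why: The C3–H of an alkoxyflavone, alpha to the carbonyl on the enol-ether double bond, is removed by the lithium amide at −78 °C (known C3 lithiation of flavones), the vinyllithium is borylated, and the boronate undergoes 1,2-migration to oxygen with H2O2, an oxidant that does not epoxidise isolated prenyl olefins.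

Step 13
Reactants: 23 3-hydroxy-7-methoxy-5-(methoxymethoxy)-2-[4-methoxy-3-(methoxymethoxy)phenyl]-6,8-bis(3-methylbut-2-enyl)chromen-4-one
Product: 24 3,5-dihydroxy-2-(3-hydroxy-4-methoxyphenyl)-7-methoxy-6,8-bis(3-methylbut-2-enyl)chromen-4-one (CNP0261856.0)
Conditions: 3 M aq HCl, MeOH, 50 °C
Reagents that add atoms: none
Why: Acid-catalysed acetal methanolysis removes both MOM ethers, and because the released 5-hydroxyl is hydrogen-bonded to the C4 carbonyl and there is no free 7-hydroxyl, acid-promoted chroman formation with the prenyl groups should stay minor under these mild conditions.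

Compound list
1 | methyl 2,4,6-trihydroxybenzoate | COC(=O)c1c(O)cc(O)cc1O | starting material
2 | prenyl bromide (1-bromo-3-methylbut-2-ene) | CC(C)=CCBr | starting material
3 | methyl 2,4,6-trihydroxy-3,5-bis(3-methylbut-2-enyl)benzoate | COC(=O)c1c(O)c(CC=C(C)C)c(O)c(CC=C(C)C)c1O | intermediate
4 | methyl 2,6-dihydroxy-4-methoxy-3,5-bis(3-methylbut-2-enyl)benzoate | COC(=O)c1c(O)c(CC=C(C)C)c(OC)c(CC=C(C)C)c1O | intermediate
5 | 2,6-dihydroxy-4-methoxy-3,5-bis(3-methylbut-2-enyl)benzoic acid | OC(=O)c1c(O)c(CC=C(C)C)c(OC)c(CC=C(C)C)c1O | intermediate (not isolated)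
6 | 5-methoxy-4,6-bis(3-methylbut-2-enyl)benzene-1,3-diol | COc1c(CC=C(C)C)c(O)cc(O)c1CC=C(C)C | intermediate
7 | 2-bromo-5-methoxy-4,6-bis(3-methylbut-2-enyl)benzene-1,3-diol | COc1c(CC=C(C)C)c(O)c(Br)c(O)c1CC=C(C)C | intermediate
8 | 2-bromo-5-methoxy-3-(methoxymethoxy)-4,6-bis(3-methylbut-2-enyl)phenol | COCOc1c(Br)c(O)c(CC=C(C)C)c(OC)c1CC=C(C)C | intermediate
9 | [2-bromo-5-methoxy-3-(methoxymethoxy)-4,6-bis(3-methylbut-2-enyl)phenoxy]trimethylsilane | COCOc1c(Br)c(O[Si](C)(C)C)c(CC=C(C)C)c(OC)c1CC=C(C)C | intermediate
10 | [2-lithio-5-methoxy-3-(methoxymethoxy)-4,6-bis(3-methylbut-2-enyl)phenoxy]trimethylsilane | COCOc1c([Li])c(O[Si](C)(C)C)c(CC=C(C)C)c(OC)c1CC=C(C)C | intermediate (not isolated)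
11 | lithium 5-methoxy-3-(methoxymethoxy)-4,6-bis(3-methylbut-2-enyl)-2-(trimethylsilyl)phenolate | COCOc1c([Si](C)(C)C)c(O[Li])c(CC=C(C)C)c(OC)c1CC=C(C)C | intermediate (not isolated)
12 | 5-methoxy-3-(methoxymethoxy)-4,6-bis(3-methylbut-2-enyl)-2-(trimethylsilyl)phenyl trifluoromethanesulfonate | COCOc1c([Si](C)(C)C)c(OS(=O)(=O)C(F)(F)F)c(CC=C(C)C)c(OC)c1CC=C(C)C | intermediate
13 | isovanillin (3-hydroxy-4-methoxybenzaldehyde) | COc1ccc(C=O)cc1O | starting material
14 | 4-methoxy-3-(methoxymethoxy)benzaldehyde | COCOc1cc(C=O)ccc1OC | intermediate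
15 | 4-(2,2-dibromoethenyl)-1-methoxy-2-(methoxymethoxy)benzene | COCOc1cc(C=C(Br)Br)ccc1OC | intermediate
16 | lithium [4-methoxy-3-(methoxymethoxy)phenyl]acetylide | [Li]C#Cc1ccc(OC)c(OCOC)c1 | intermediate (not isolated)
17 | 3-[4-methoxy-3-(methoxymethoxy)phenyl]prop-2-ynoic acid | COCOc1cc(C#CC(=O)O)ccc1OC | intermediate
18 | 1,2-didehydro-5-methoxy-3-(methoxymethoxy)-4,6-bis(3-methylbut-2-enyl)benzene (aryne) | COCOC1=C(CC=C(C)C)C(OC)=C(CC=C(C)C)C#C1 | intermediate (not isolated)
19 | caesium 3-methoxy-5-(methoxymethoxy)-6-{3-[4-methoxy-3-(methoxymethoxy)phenyl]prop-2-ynoyl}-2,4-bis(3-methylbut-2-enyl)phenolate | [Cs+].COCOc1c(C(=O)C#Cc2ccc(OC)c(OCOC)c2)c([O-])c(CC=C(C)C)c(OC)c1CC=C(C)C | intermediate (not isolated)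
20 | 7-methoxy-5-(methoxymethoxy)-2-[4-methoxy-3-(methoxymethoxy)phenyl]-6,8-bis(3-methylbut-2-enyl)chromen-4-one | COc1ccc(-c2cc(=O)c3c(OCOC)c(CC=C(C)C)c(OC)c(CC=C(C)C)c3o2)cc1OCOC | intermediate
21 | 3-lithio-7-methoxy-5-(methoxymethoxy)-2-[4-methoxy-3-(methoxymethoxy)phenyl]-6,8-bis(3-methylbut-2-enyl)chromen-4-one | COc1ccc(-c2oc3c(CC=C(C)C)c(OC)c(CC=C(C)C)c(OCOC)c3c(=O)c2[Li])cc1OCOC | intermediate (not isolated)
22 | dimethyl {7-methoxy-5-(methoxymethoxy)-2-[4-methoxy-3-(methoxymethoxy)phenyl]-6,8-bis(3-methylbut-2-enyl)-4-oxochromen-3-yl}boronate | COB(OC)c1c(-c2ccc(OC)c(OCOC)c2)oc2c(CC=C(C)C)c(OC)c(CC=C(C)C)c(OCOC)c2c1=O | intermediate (not isolated)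
23 | 3-hydroxy-7-methoxy-5-(methoxymethoxy)-2-[4-methoxy-3-(methoxymethoxy)phenyl]-6,8-bis(3-methylbut-2-enyl)chromen-4-one | COc1ccc(-c2oc3c(CC=C(C)C)c(OC)c(CC=C(C)C)c(OCOC)c3c(=O)c2O)cc1OCOC | intermediate
24 | 3,5-dihydroxy-2-(3-hydroxy-4-methoxyphenyl)-7-methoxy-6,8-bis(3-methylbut-2-enyl)chromen-4-one | COc1ccc(-c2oc3c(CC=C(C)C)c(OC)c(CC=C(C)C)c(O)c3c(=O)c2O)cc1O | target

Total step count: 13. Longest linear sequence: 10 steps (steps 1–7 and 11–13, from 1).

Steps most likely to fail

1. Step 11. The crowded aryne may be consumed by an ene reaction with a prenyl double bond of a second molecule before the carboxylate reaches C8a. The C4a aryl anion may also be protonated before acyl transfer, so that the sequence stops at the aryl propiolate, or the first addition may lose its regiocontrol. The fallback builds the ynone stepwise by known chemistry, without an aryne; it sets out from resorcinol 6 and lithium acetylide 16 and comes back to the route at phenoxide 19 and flavone 20. Both phenols of 6 are capped with MOMCl/NaH in DMF to give 3-methoxy-1,5-bis(methoxymethoxy)-2,4-bis(3-methylbut-2-enyl)benzene F1. Quenching acetylide 16 with DMF gives 3-[4-methoxy-3-(methoxymethoxy)phenyl]prop-2-ynal F2. Directed ortho-lithiation of F1 at its only aryl C–H, between the two acetal ethers (n-BuLi, THF, 0 °C), and addition to F2 at −78 °C should give the racemic propargylic alcohol 1-[4-methoxy-2,6-bis(methoxymethoxy)-3,5-bis(3-methylbut-2-enyl)phenyl]-3-[4-methoxy-3-(methoxymethoxy)phenyl]prop-2-yn-1-ol F3. MnO2 in CH2Cl2 should oxidise it to the corresponding prop-2-yn-1-one F4. Brief treatment with dilute HCl in MeOH at 0 °C, where an acetal ortho to the carbonyl is the most labile, should free one phenol and give the 2-hydroxyaryl ynone 1-[2-hydroxy-4-methoxy-6-(methoxymethoxy)-3,5-bis(3-methylbut-2-enyl)phenyl]-3-[4-methoxy-3-(methoxymethoxy)phenyl]prop-2-yn-1-one F5. Cs2CO3 in acetone converts F5 into phenoxide 19, which closes to 20.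

2. Step 1. Alkylation at an already substituted carbon (geminal dialkylation with dearomatisation) and O-alkylation may compete with the second C-prenylation. The fallback delivers each prenyl group regiospecifically by sigmatropic rearrangement; it sets out from 1 and comes back at 4, replacing steps 1 and 2. Para-selective O-methylation of 1 (Me2SO4, K2CO3, acetone) gives methyl 2,6-dihydroxy-4-methoxybenzoate F6. Palladium-catalysed Tsuji–Trost O-allylation of both phenols with tert-butyl 2-methylbut-3-en-2-yl carbonate (Pd(PPh3)4, THF, 0 °C) gives the bis(1,1-dimethylallyl) ether methyl 4-methoxy-2,6-bis[(2-methylbut-3-en-2-yl)oxy]benzoate F7. Heating F7 in toluene at 110 °C should trigger two aromatic Claisen rearrangements. Each can only pass its allyl unit, with allylic inversion to the linear prenyl group, to the single free ortho carbon (C3 and C5), which gives 4.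

3. Step 4. Bromonium transfer to a prenyl double bond with participation of the neighbouring phenol (bromo-etherification), or oxidation of the very electron-rich ring, may compete with substitution at C2. The fallback introduces bromine through an aryllithium, so that no electrophilic bromine meets a free prenylphenol; it sets out from 6 and comes back at 8, replacing steps 4 and 5. Mono-protection of 6 (MOMCl, iPr2NEt) gives 5-methoxy-3-(methoxymethoxy)-4,6-bis(3-methylbut-2-enyl)phenol F8. Dihydropyran with PPTS gives the racemic tetrahydropyranyl ether 2-[5-methoxy-3-(methoxymethoxy)-4,6-bis(3-methylbut-2-enyl)phenoxy]oxane F9. Directed ortho-lithiation between the two acetal oxygens (n-BuLi, THF, 0 °C) and bromine transfer from 1,2-dibromotetrachloroethane, a donor inert towards olefins, should give 2-[2-bromo-5-methoxy-3-(methoxymethoxy)-4,6-bis(3-methylbut-2-enyl)phenoxy]oxane F10. PPTS in MeOH then removes the tetrahydropyranyl group in the presence of the MOM ether to give 8.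

Further compounds
F1 | step 11 | 3-methoxy-1,5-bis(methoxymethoxy)-2,4-bis(3-methylbut-2-enyl)benzene | COCOc1cc(OCOC)c(CC=C(C)C)c(OC)c1CC=C(C)C
F2 | step 11 | 3-[4-methoxy-3-(methoxymethoxy)phenyl]prop-2-ynal | COCOc1cc(C#CC=O)ccc1OC
F3 | step 11 | 1-[4-methoxy-2,6-bis(methoxymethoxy)-3,5-bis(3-methylbut-2-enyl)phenyl]-3-[4-methoxy-3-(methoxymethoxy)phenyl]prop-2-yn-1-ol (racemic) | COCOc1cc(C#CC(O)c2c(OCOC)c(CC=C(C)C)c(OC)c(CC=C(C)C)c2OCOC)ccc1OC
F4 | step 11 | 1-[4-methoxy-2,6-bis(methoxymethoxy)-3,5-bis(3-methylbut-2-enyl)phenyl]-3-[4-methoxy-3-(methoxymethoxy)phenyl]prop-2-yn-1-one | COCOc1cc(C#CC(=O)c2c(OCOC)c(CC=C(C)C)c(OC)c(CC=C(C)C)c2OCOC)ccc1OC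
F5 | step 11 | 1-[2-hydroxy-4-methoxy-6-(methoxymethoxy)-3,5-bis(3-methylbut-2-enyl)phenyl]-3-[4-methoxy-3-(methoxymethoxy)phenyl]prop-2-yn-1-one | COCOc1cc(C#CC(=O)c2c(O)c(CC=C(C)C)c(OC)c(CC=C(C)C)c2OCOC)ccc1OC
F6 | step 1 | methyl 2,6-dihydroxy-4-methoxybenzoate | COC(=O)c1c(O)cc(OC)cc1O
F7 | step 1 | methyl 4-methoxy-2,6-bis[(2-methylbut-3-en-2-yl)oxy]benzoate | COC(=O)c1c(OC(C)(C)C=C)cc(OC)cc1OC(C)(C)C=C
F8 | step 4 | 5-methoxy-3-(methoxymethoxy)-4,6-bis(3-methylbut-2-enyl)phenol | COCOc1cc(O)c(CC=C(C)C)c(OC)c1CC=C(C)C
F9 | step 4 | 2-[5-methoxy-3-(methoxymethoxy)-4,6-bis(3-methylbut-2-enyl)phenoxy]oxane (racemic) | COCOc1cc(OC2CCCCO2)c(CC=C(C)C)c(OC)c1CC=C(C)C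
F10 | step 4 | 2-[2-bromo-5-methoxy-3-(methoxymethoxy)-4,6-bis(3-methylbut-2-enyl)phenoxy]oxane (racemic) | COCOc1c(Br)c(OC2CCCCO2)c(CC=C(C)C)c(OC)c1CC=C(C)C
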